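**Assumption:** the target has no stereocentre and no stereogenic double bond. It is a single achiral compound, so no enantioselective step is needed.

## Retrosynthetic overview
1. 15 ⇐ 13 by fourfold O-demethylation. 13 ⇐ 11 by removal of two ketone oxygens. 11 ⇐ 10 by saturation of two C=C bonds.
2. Key disconnection: the C1–C2 and C13–C14 bonds of the C14 tether. They come from a twofold intermolecular directed aldol between the kinetic bis-enolate of dodecane-2,11-dione (4) and two molecules of 3,5-dimethoxybenzaldehyde (5).
3. 4 ⇐ sebacoyl chloride (1) through the bis-Weinreb amide 2 and MeMgBr.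
4. No ring is formed. Both benzene rings are bought intact in 5.

## Route

**Step 1**
Reactants: 1 sebacoyl chloride
Product: 2 N1,N10-dimethoxy-N1,N10-dimethyldecanediamide
Conditions: MeNHOMe·HCl (2.4 equiv), Et3N (5 equiv), CH2Cl2, 0 °C → rt, 3 h
Reagents that add atoms: N,O-dimethylhydroxylamine hydrochloride, CNOC.Cl
Why: Weinreb amide formation by N-acylation, in which the hydroxylamine freed by Et3N is acylated cleanly by the acid chloride at both termini and no stereocentre is created.

**Step 2**
Reactants: 2 N1,N10-dimethoxy-N1,N10-dimethyldecanediamide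
Product: 4 dodecane-2,11-dione, via bis-magnesium tetrahedral chelate 3 (not isolated)
Conditions: MeMgBr (3.0 M in Et2O, 3.0 equiv), THF, 0 °C, 2 h; then 1 M HCl, 0 °C
Reagents that add atoms: methylmagnesium bromide, C[Mg]Br
Why: Weinreb ketone synthesis, in which each amide takes up exactly one MeMgBr because the five-membered Mg chelate 3 survives until the acidic quench, so no tertiary alcohol forms and no stereocentre remains in 4.

**Step 3 (key step)**
Reactants: 4 dodecane-2,11-dione; 5 3,5-dimethoxybenzaldehyde (2.3 equiv)
Product: 8 1,14-bis(3,5-dimethoxyphenyl)-1,14-dihydroxytetradecane-3,12-dione (dl/meso mixture), via dilithium bis-enolate 6 (not isolated), via dilithium bis-aldolate 7 (not isolated)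
Conditions: LiN(i-Pr)2 (LDA, 2.0 M commercial solution, 2.2 equiv), THF, −78 °C, 4 added slowly to the base, 45 min; 5 in THF, −78 °C, 30 min; AcOH/THF, −78 °C
Reagents that add atoms: none
Why: Twofold directed (crossed) aldol addition, in which inverse addition of 4 to the hindered amide base at −78 °C deprotonates irreversibly at the two CH3 groups, the non-enolisable aldehyde 5 can act only as acceptor, and the two new carbinol stereocentres form without control (dl/meso about 1:1), which is harmless because both are erased in step 4.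

**Step 4**
Reactants: 8 1,14-bis(3,5-dimethoxyphenyl)-1,14-dihydroxytetradecane-3,12-dione
Product: 10 (1E,13E)-1,14-bis(3,5-dimethoxyphenyl)tetradeca-1,13-diene-3,12-dione, via bis-mesylate 9 (not isolated)
Conditions: MsCl (3 equiv), Et3N (8 equiv), CH2Cl2, 0 °C → rt, 3 h
Reagents that add atoms: none
Why: Mesylation followed by E1cB β-elimination, in which the benzylic mesylate 9 lies β to a ketone whose α-protons Et3N removes easily, so mesylate is expelled to give the aryl-conjugated E-enone at both ends, erasing the two carbinol stereocentres and creating none.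

**Step 5**
Reactants: 10 (1E,13E)-1,14-bis(3,5-dimethoxyphenyl)tetradeca-1,13-diene-3,12-dione
Product: 11 1,14-bis(3,5-dimethoxyphenyl)tetradecane-3,12-dione
Conditions: H2 (1 atm), 10% Pd/C, EtOAc, rt, 4 h
Reagents that add atoms: none
Why: Heterogeneous catalytic hydrogenation, in which the two conjugated unhindered C=C bonds are saturated on Pd at 1 atm while isolated dialkyl ketones, aryl methyl ethers and the arenes are inert under these neutral conditions, and no stereocentre arises.

**Step 6**
Reactants: 11 1,14-bis(3,5-dimethoxyphenyl)tetradecane-3,12-dione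
Product: 13 1,14-bis(3,5-dimethoxyphenyl)tetradecane, via bis-hydrazone 12 (not isolated)
Conditions: N2H4·H2O (20 equiv), KOH (8 equiv), diethylene glycol, N2, 130 °C, 2 h; distil off H2O/N2H4, then 195–200 °C, 4 h
Reagents that add atoms: none
Why: Wolff–Kishner reduction (Huang-Minlon procedure), in which a large excess of hydrazine turns both unhindered dialkyl ketones into hydrazones 12 rather than azines and hot KOH then drives irreversible loss of N2 to leave CH2 groups, the aryl methyl ethers being the only other functionality and any stray phenol converging on 15 in step 7.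

**Step 7**
Reactants: 13 1,14-bis(3,5-dimethoxyphenyl)tetradecane
Product: 15 bisnorstriatol [5,5'-(tetradecane-1,14-diyl)bis(benzene-1,3-diol)], via tetrakis(dibromoboryl) ether 14 (not isolated)
Conditions: BBr3 (1.0 M in CH2Cl2, 8 equiv), CH2Cl2, Ar, −78 °C → rt, 16 h; then ice/H2O, EtOAc extraction
Reagents that add atoms: none
Why: Lewis-acid aryl methyl ether cleavage with BBr3, in which each ArO–CH3 oxygen binds boron and bromide attacks the methyl carbon in an SN2 step to give aryl borate 14, which water hydrolyses to the free resorcinols, with nothing in the saturated tether able to react and no stereocentre involved.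

## Compound list
1 | sebacoyl chloride (decanedioyl dichloride) | ClC(=O)CCCCCCCCC(=O)Cl | starting material
2 | N1,N10-dimethoxy-N1,N10-dimethyldecanediamide (bis-Weinreb amide) | CON(C)C(=O)CCCCCCCCC(=O)N(C)OC | intermediate
3 | bis-magnesium tetrahedral chelate (bromomagnesium hemiaminalate at both termini; not isolated; stereocentres uncontrolled) | CON(C)C(C)(O[Mg]Br)CCCCCCCCC(C)(O[Mg]Br)N(C)OC | intermediate
4 | dodecane-2,11-dione | CC(=O)CCCCCCCCC(C)=O | intermediate
5 | 3,5-dimethoxybenzaldehyde | COc1cc(C=O)cc(OC)c1 | starting material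
6 | dilithium dodeca-1,11-diene-2,11-diolate (kinetic bis-enolate; not isolated) | [Li]OC(=C)CCCCCCCCC(=C)O[Li] | intermediate
7 | dilithium bis-aldolate of 8 (not isolated; dl/meso mixture) | COc1cc(OC)cc(C(O[Li])CC(=O)CCCCCCCCC(=O)CC(O[Li])c2cc(OC)cc(OC)c2)c1 | intermediate
8 | 1,14-bis(3,5-dimethoxyphenyl)-1,14-dihydroxytetradecane-3,12-dione (dl/meso mixture, both centres removed in step 4) | COc1cc(OC)cc(C(O)CC(=O)CCCCCCCCC(=O)CC(O)c2cc(OC)cc(OC)c2)c1 | intermediate
9 | 1,14-bis(3,5-dimethoxyphenyl)-3,12-dioxotetradecane-1,14-diyl dimethanesulfonate (not isolated; dl/meso mixture) | COc1cc(OC)cc(C(OS(C)(=O)=O)CC(=O)CCCCCCCCC(=O)CC(OS(C)(=O)=O)c2cc(OC)cc(OC)c2)c1 | intermediate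
10 | (1E,13E)-1,14-bis(3,5-dimethoxyphenyl)tetradeca-1,13-diene-3,12-dione | COc1cc(OC)cc(/C=C/C(=O)CCCCCCCCC(=O)/C=C/c2cc(OC)cc(OC)c2)c1 | intermediate
11 | 1,14-bis(3,5-dimethoxyphenyl)tetradecane-3,12-dione | COc1cc(OC)cc(CCC(=O)CCCCCCCCC(=O)CCc2cc(OC)cc(OC)c2)c1 | intermediate
12 | bis-hydrazone of 11 (not isolated; C=N geometry mixed) | COc1cc(OC)cc(CCC(=NN)CCCCCCCCC(=NN)CCc2cc(OC)cc(OC)c2)c1 | intermediate
13 | 1,14-bis(3,5-dimethoxyphenyl)tetradecane | COc1cc(OC)cc(CCCCCCCCCCCCCCc2cc(OC)cc(OC)c2)c1 | intermediate
14 | tetrakis(dibromoboryl) ether of 15 (not isolated) | BrB(Br)Oc1cc(OB(Br)Br)cc(CCCCCCCCCCCCCCc2cc(OB(Br)Br)cc(OB(Br)Br)c2)c1 | intermediate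
15 | bisnorstriatol, 5,5'-(tetradecane-1,14-diyl)bis(benzene-1,3-diol), achiral | Oc1cc(O)cc(CCCCCCCCCCCCCCc2cc(O)cc(O)c2)c1 | target

## Counts
- Total steps: 7.
- Longest linear sequence: 7 steps (1 → 2 → 4 → 8 → 10 → 11 → 13 → 15). Compound 5 is bought and enters at step 3.

## Three steps most likely to fail, with fallbacks

**Step 3 (double directed aldol).**
- Risks: incomplete double enolisation, leakage to the internal enolate, mono-adduct formation, and retro-aldol on work-up.
- Fallback: it sets out from 4. The kinetic bis-enolate 6 is trapped with Me3SiCl at −78 °C to give 2,11-bis(trimethylsilyloxy)dodeca-1,11-diene F1.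
- F1 is isolated, so its regiochemical purity can be checked and improved by distillation.
- F1 is then used as a neutral nucleophile in a TiCl4-promoted Mukaiyama aldol addition to 5 (CH2Cl2, −78 °C, aqueous work-up).
- The fallback comes back to the route at 8.

**Step 6 (double Wolff–Kishner).**
- Risks: azine or oligomer formation from the difunctional substrate, reduction at only one end, and partial ether cleavage in hot KOH.
- Fallback: it sets out from 11. Thioketalisation with 1,2-ethanedithiol and BF3·OEt2 in CH2Cl2 gives 2,2'-(octane-1,8-diyl)bis{2-[2-(3,5-dimethoxyphenyl)ethyl]-1,3-dithiolane} F2.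
- F2 is desulfurised with Raney Ni in refluxing EtOH (Mozingo reduction) under neutral conditions.
- The fallback comes back to the route at 13.

**Step 4 (double mesylation/elimination).**
- Risks: retro-aldol of 8 under amine base, diversion to a benzylic chloride, and elimination at only one end.
- Fallback: it sets out from 8. Acetylation (Ac2O, pyridine, catalytic DMAP, 0 °C) gives 1,14-bis(3,5-dimethoxyphenyl)-3,12-dioxotetradecane-1,14-diyl diacetate F3.
- The benzylic C–O bonds of F3 are cleaved directly by hydrogenolysis (H2, 3 atm, 10% Pd/C, EtOH/AcOH).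
- Any F3 that eliminates to 10 on the way is hydrogenated in the same flask.
- The fallback bypasses 10 and comes back to the route at 11.

## Further compounds
F1 | step 3 | 2,11-bis(trimethylsilyloxy)dodeca-1,11-diene | C=C(O[Si](C)(C)C)CCCCCCCCC(=C)O[Si](C)(C)C
F2 | step 6 | 2,2'-(octane-1,8-diyl)bis{2-[2-(3,5-dimethoxyphenyl)ethyl]-1,3-dithiolane} | COc1cc(OC)cc(CCC2(SCCS2)CCCCCCCCC2(SCCS2)CCc2cc(OC)cc(OC)c2)c1
F3 | step 4 | 1,14-bis(3,5-dimethoxyphenyl)-3,12-dioxotetradecane-1,14-diyl diacetate (dl/meso mixture) | COc1cc(OC)cc(C(OC(C)=O)CC(=O)CCCCCCCCC(=O)CC(OC(C)=O)c2cc(OC)cc(OC)c2)c1
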